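We will rank the set-ups by one number first, and let the rest of the chemistry follow it.

    partner + single product → bis adduct + by-product (k1 = 10.3 M⁻¹ min⁻¹)
    single product ⇌ isomer of the product (K2 = 2.3, k2 = 0.103 min⁻¹)
    starting material + partner → single product + by-product (k3 = 10.1 M⁻¹ min⁻¹)
    partner + bis adduct → triple product + by-product (k4 = 22.6 M⁻¹ min⁻¹)

| setting | delta | beta | alpha | eta |
|---|---|---|---|---|
| starting material | 16 mM | 16 mM (fed, over 12.5 min) | 16 mM | 16 mM |
| partner | 20.8 mM | 20.8 mM | 20.8 mM | 20.8 mM (fed, over 12.5 min) |
| time | 25 min | 25 min |  | 25 min |
| remark | everything together in a closed stirred flask, run for 25 min | a stirred flask in which starting material is dosed at a steady rate over 12.5 min without added volume, worked up at 25 min | a single well-mixed tank run continuously and read at steady state, 25 min in it on average | all but partner at the start; partner goes in evenly over 12.5 min, the run ends at 25 min |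

* the set-up with the highest share of single product in all that became single product or bis adduct or triple product or isomer of the product, at the outlet or at the end ("none" if the first two lie within 2 percentage points) (delta / beta / alpha / eta / none)
* share of single product in all that became single product or bis adduct or triple product or isomer of the product, at the outlet or at the end, delta
* share of single product in all that became single product or bis adduct or triple product or isomer of the product, at the outlet or at the end, beta
* share of single product in all that became single product or bis adduct or triple product or isomer of the product, at the outlet or at the end, alpha
* share of single product in all that became single product or bis adduct or triple product or isomer of the product, at the outlet or at the end, eta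

- the stated concentrations are those of everything mixed, before any reaction; amounts are the same in each set-up
- the feed brings no volume worth counting
- run time (delta): 25 min

**In the flask.** Starting material and partner make single product, partner carries it on to bis adduct and triple product, and single product also turns into its isomer with no partner involved. We watch the split, [single product] / ([single product] + [isomer of the product]). The asked share is the split times the pair's share of all product.

**Closed and dosed.** The pair relaxes in 6.77 min, less than the 12.5 min that remain after dosing ends in beta and eta, and delta runs for the full 25 min. So in delta, beta and eta the split drifts towards its equilibrium value, 30.3%.

**The tank.** In alpha, the isomer balance has no partner term. [isomer of the product] / [single product] is the forward constant 0.103 min⁻¹ over the sum of the washout 0.0400 min⁻¹ and the back constant 0.0448 min⁻¹, which gives 1.21. The steady-state tank split is therefore 45.1%, which is higher than the equilibrium value. We expect alpha to lead unless its pair's share is poorer. Leave the stay alone, since at 75.0 min the reckoned split is lower, 36.1%. This reckoning points to a leader, not the four shares.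

**The forecast.** It names alpha, with 21% for delta, 23% for beta, 27.8% for alpha and 25% for eta, and it calls the lead “only just beyond the 2-point cut-off”.

**The result.** The simulation gives alpha at 27.8%, with 20.7% for delta, 23.6% for beta and 24.4% for eta. With the turning into isomer struck out, delta reads 49.9%. Dividing alpha's share by the tank split puts the pair at 61.5% of all product. Holding that pair share, the split of 36.1% at a stay of 75.0 min gives 22.2%. The tank at that stay reads 21.2%.

(The rate constants come from no measurement; the rest is arithmetic.)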